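**Assumption:** each chiral ligand (steps 2, 6, 9) is used as the enantiomer that gives the configuration drawn; the sense of induction is checked on the first run by chiral GC/HPLC, and the antipodal ligands are equally accessible.

## Retrosynthetic overview

1. Target 18 comes from formate 16 by oxidative cleavage of a terminal vinyl group (a latent CO2H). The C6 CH2OCHO group comes from catalytic asymmetric hydroxymethylation of the α′-silyl dienol ether of enone 12.
2. Enone 12 comes from alkyne 10 and cyclobutanone 11 by a Ni(0)-catalysed two-carbon ring expansion (4 → 6): the alkyne inserts into the C(O)–CH2 bond, forming C1–C2, C3–C4 and the tetrasubstituted alkene in one step.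
3. Alkyne 10 comes from terminal alkyne 6 and crotyl phosphate 8 by Cu-catalysed enantioselective SN2′ alkynylation, which sets the side-chain stereocentre.
4. Alkyne 6 comes from 3-bromocyclohexenone 1 and TMS-acetylene 2: Sonogashira coupling, Cu-catalysed asymmetric 1,4-methyl addition (quaternary centre), gem-dimethylation of the ketone, desilylation.
5. Ring order: the trimethylcyclohexane ring is the six-membered ring of 1, carried from the start; the cyclohexenone ring is formed second, in the ring expansion.

## Route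

Step 1
Reactants: 1 3-bromocyclohex-2-en-1-one; 2 ethynyltrimethylsilane
Product: 3 3-[(trimethylsilyl)ethynyl]cyclohex-2-en-1-one
Conditions: PdCl2(PPh3)2 (2 mol%), CuI (4 mol%), Et3N, THF, rt
Reagents that add atoms: none
Why: Sonogashira coupling; the β-bromoenone is an activated vinyl halide that adds oxidatively to Pd(0) at room temperature, and no stereocentre is involved.

Step 2
Reactants: 3 3-[(trimethylsilyl)ethynyl]cyclohex-2-en-1-one
Product: 4 (3S)-3-methyl-3-[(trimethylsilyl)ethynyl]cyclohexan-1-one
Conditions: MeMgBr (1.2 equiv), Cu(OTf)2 (6 mol%), chiral hydroxyalkyl-imidazolinium salt (NHC precursor, 9 mol%), Et2O, −10 °C; aq. NH4Cl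
Reagents that add atoms: methylmagnesium bromide C[Mg]Br
Why: Copper/NHC-catalysed asymmetric conjugate addition of a Grignard reagent to a cyclic enynone, 1,4-selective because the silylated alkyne terminus disfavours 1,6-attack, with the quaternary stereocentre (S) set by ligand-controlled facial delivery of methyl.

Step 3
Reactants: 4 (3S)-3-methyl-3-[(trimethylsilyl)ethynyl]cyclohexan-1-one
Product: 5 trimethyl{[(1S)-1,3,3-trimethylcyclohexyl]ethynyl}silane
Conditions: Me2Zn (2.2 equiv), TiCl4 (2.2 equiv), CH2Cl2, −30 °C; then 4, −30 → 0 °C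
Reagents that add atoms: dimethylzinc C[Zn]C (delivers both methyl groups through dimethyltitanium dichloride C[Ti](C)(Cl)Cl formed in the flask with TiCl4)
Why: Reetz geminal dimethylation, in which methyl addition gives a tertiary titanium alkoxide that ionises to a tertiary cation and is captured by a second Ti–CH3, turning C=O into C(CH3)2 without touching the quaternary stereocentre.

Step 4
Reactants: 5 trimethyl{[(1S)-1,3,3-trimethylcyclohexyl]ethynyl}silane
Product: 6 (1S)-1-ethynyl-1,3,3-trimethylcyclohexane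
Conditions: K2CO3 (0.2 equiv), MeOH, rt
Reagents that add atoms: none
Why: Base-catalysed protodesilylation (methanolysis of the C(sp)–Si bond); the stereocentre is not involved.

Step 5
Reactants: 7 (E)-but-2-en-1-ol
Product: 8 diethyl (E)-but-2-en-1-yl phosphate
Conditions: ClP(O)(OEt)2 (1.1 equiv), Et3N, DMAP (5 mol%), CH2Cl2, 0 °C → rt
Reagents that add atoms: diethyl chlorophosphate CCOP(=O)(Cl)OCC
Why: O-phosphorylation of a primary allylic alcohol; the alkene geometry is retained.

Step 6
Reactants: 6 (1S)-1-ethynyl-1,3,3-trimethylcyclohexane; 8 diethyl (E)-but-2-en-1-yl phosphate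
Product: 10 (1S)-1,3,3-trimethyl-1-[(3S)-3-methylpent-4-en-1-yn-1-yl]cyclohexane, via alkynylalane 9 (not isolated)
Conditions: DIBAL-H (1.0 equiv), Et3N (5 mol%), hexanes, 55 °C; then 8 (1.2 equiv), CuCl2·2H2O (5 mol%), chiral sulfonate-NHC–Ag complex (2.5 mol%), THF, −15 °C
Reagents that add atoms: none
Why: Deprotonative alumination of the terminal alkyne followed by NHC–Cu-catalysed enantioselective allylic substitution (SN2′) on the (E)-allylic phosphate, which forms the C(sp)–C(sp3) bond at the γ-carbon and sets the side-chain stereocentre (S) under catalyst control, independent of the remote quaternary centre.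

Step 7
Reactants: 10 (1S)-1,3,3-trimethyl-1-[(3S)-3-methylpent-4-en-1-yn-1-yl]cyclohexane; 11 cyclobutanone
Product: 12 2-[(2S)-but-3-en-2-yl]-3-[(1S)-1,3,3-trimethylcyclohexyl]cyclohex-2-en-1-one
Conditions: Ni(cod)2 (10 mol%), PCy3 (20 mol%), 11 (3 equiv), toluene, 100 °C, sealed tube
Reagents that add atoms: none
Why: Proposed new method: Ni(0)-catalysed [4+2] ring expansion of cyclobutanone by insertion of an unsymmetrical internal alkyne flanked by a quaternary and a tertiary propargylic carbon (a skipped enyne) into the C(O)–CH2 bond; oxidative cyclisation of C=O and the alkyne on Ni(0) should form the C–C bond at the less hindered alkyne carbon (the one bearing CH(CH3)CH=CH2, leaving the tert-alkyl-substituted carbon on nickel), strain-driven β-carbon elimination then opens the four-membered ring to a seven-membered nickelacycle, and C(sp2)–C(sp3) reductive elimination gives the cyclohexenone with the tert-alkyl group at C3 and the butenyl group at C2, both stereocentres being retained because no bond to them is broken under neutral conditions; the closest known reaction type is the Ni(0)/phosphine-catalysed insertion of simple dialkyl or aryl alkynes into 3-substituted cyclobutanones, not yet shown for an alkyne of this kind.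

Step 8
Reactants: 12 2-[(2S)-but-3-en-2-yl]-3-[(1S)-1,3,3-trimethylcyclohexyl]cyclohex-2-en-1-one
Product: 14 trimethyl({6-[(2S)-but-3-en-2-yl]-5-[(1S)-1,3,3-trimethylcyclohexyl]cyclohexa-1,5-dien-1-yl}oxy)silane, via lithium dienolate 13 (not isolated)
Conditions: LDA (1.1 equiv), THF, −78 °C; TMSCl (1.3 equiv), −78 → 0 °C
Reagents that add atoms: chlorotrimethylsilane C[Si](C)(C)Cl
Why: Kinetic α′-deprotonation of the enone and O-silylation to the cross-conjugated silyl dienol ether; C4 is shielded by the tert-alkyl group and the side-chain C–H is not conjugated to the carbonyl, so its stereocentre is safe.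

Step 9
Reactants: 14 trimethyl({6-[(2S)-but-3-en-2-yl]-5-[(1S)-1,3,3-trimethylcyclohexyl]cyclohexa-1,5-dien-1-yl}oxy)silane
Product: 15 (6S)-2-[(2S)-but-3-en-2-yl]-6-(hydroxymethyl)-3-[(1S)-1,3,3-trimethylcyclohexyl]cyclohex-2-en-1-one
Conditions: Sc(OTf)3 (10 mol%), chiral 6,6′-bis(1-hydroxy-2,2-dimethylpropyl)-2,2′-bipyridine (12 mol%), aq. HCHO (5 equiv), DME–H2O (9:1), −20 °C
Reagents that add atoms: formaldehyde C=O
Why: Catalytic asymmetric Mukaiyama aldol (hydroxymethylation) in aqueous medium with a chiral Sc(III)–bipyridine complex; the dienol ether can only react at C6, and the catalyst selects the enolate face to set C6 (S).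

Step 10
Reactants: 15 (6S)-2-[(2S)-but-3-en-2-yl]-6-(hydroxymethyl)-3-[(1S)-1,3,3-trimethylcyclohexyl]cyclohex-2-en-1-one
Product: 16 {(1S)-3-[(2S)-but-3-en-2-yl]-2-oxo-4-[(1S)-1,3,3-trimethylcyclohexyl]cyclohex-3-en-1-yl}methyl formate
Conditions: HCO2Ac (3 equiv), pyridine, CH2Cl2, −20 → 0 °C
Reagents that add atoms: acetic formic anhydride CC(=O)OC=O
Why: O-formylation of the primary alcohol with the mixed anhydride (formyl transfer is faster than acetyl transfer); weak base at low temperature avoids β-elimination and C6 epimerisation.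

Step 11
Reactants: 16 {(1S)-3-[(2S)-but-3-en-2-yl]-2-oxo-4-[(1S)-1,3,3-trimethylcyclohexyl]cyclohex-3-en-1-yl}methyl formate
Product: 18 (2R)-2-{(5S)-5-[(formyloxy)methyl]-6-oxo-2-[(1S)-1,3,3-trimethylcyclohexyl]cyclohex-1-en-1-yl}propanoic acid, via aldehyde 17 (not isolated)
Conditions: O3, MeCN–H2O (9:1), 0 °C (indicator end-point, N2 purge); then NaClO2, NaH2PO4, 0 °C → rt
Reagents that add atoms: ozone [O-][O+]=O; sodium chlorite [Na+].[O-]Cl=O
Why: One-pot ozonolysis and Pinnick-type chlorite oxidation; ozone cleaves the terminal vinyl group much faster than the hindered, electron-poor tetrasubstituted enone, water converts the carbonyl oxide into the aldehyde, and buffered chlorite oxidises it at pH about 4, where the α-stereocentre (unchanged in space, R by CIP because CO2H now outranks the ring carbon) and the formate survive.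

## Compound list

1 | 3-bromocyclohex-2-en-1-one | O=C1CCCC(Br)=C1 | starting material
2 | ethynyltrimethylsilane | C#C[Si](C)(C)C | starting material
3 | 3-[(trimethylsilyl)ethynyl]cyclohex-2-en-1-one | O=C1CCCC(C#C[Si](C)(C)C)=C1 | intermediate
4 | (3S)-3-methyl-3-[(trimethylsilyl)ethynyl]cyclohexan-1-one | C[Si](C)(C)C#C[C@@]1(C)CCCC(=O)C1 | intermediate
5 | trimethyl{[(1S)-1,3,3-trimethylcyclohexyl]ethynyl}silane | C[Si](C)(C)C#C[C@@]1(C)CCCC(C)(C)C1 | intermediate
6 | (1S)-1-ethynyl-1,3,3-trimethylcyclohexane | C#C[C@@]1(C)CCCC(C)(C)C1 | intermediate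
7 | (E)-but-2-en-1-ol | C/C=C/CO | starting material
8 | diethyl (E)-but-2-en-1-yl phosphate | C/C=C/COP(=O)(OCC)OCC | intermediate
9 | diisobutyl{[(1S)-1,3,3-trimethylcyclohexyl]ethynyl}alane | CC(C)C[Al](CC(C)C)C#C[C@@]1(C)CCCC(C)(C)C1 | intermediate (not isolated)
10 | (1S)-1,3,3-trimethyl-1-[(3S)-3-methylpent-4-en-1-yn-1-yl]cyclohexane | C[C@@H](C=C)C#C[C@@]1(C)CCCC(C)(C)C1 | intermediate
11 | cyclobutanone | O=C1CCC1 | starting material
12 | 2-[(2S)-but-3-en-2-yl]-3-[(1S)-1,3,3-trimethylcyclohexyl]cyclohex-2-en-1-one | C[C@@H](C=C)C1=C([C@@]2(C)CCCC(C)(C)C2)CCCC1=O | intermediate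
13 | lithium 6-[(2S)-but-3-en-2-yl]-5-[(1S)-1,3,3-trimethylcyclohexyl]cyclohexa-1,5-dien-1-olate | C[C@@H](C=C)C1=C([C@@]2(C)CCCC(C)(C)C2)CCC=C1[O-].[Li+] | intermediate (not isolated)
14 | trimethyl({6-[(2S)-but-3-en-2-yl]-5-[(1S)-1,3,3-trimethylcyclohexyl]cyclohexa-1,5-dien-1-yl}oxy)silane | C[C@@H](C=C)C1=C([C@@]2(C)CCCC(C)(C)C2)CCC=C1O[Si](C)(C)C | intermediate
15 | (6S)-2-[(2S)-but-3-en-2-yl]-6-(hydroxymethyl)-3-[(1S)-1,3,3-trimethylcyclohexyl]cyclohex-2-en-1-one | C[C@@H](C=C)C1=C([C@@]2(C)CCCC(C)(C)C2)CC[C@@H](CO)C1=O | intermediate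
16 | {(1S)-3-[(2S)-but-3-en-2-yl]-2-oxo-4-[(1S)-1,3,3-trimethylcyclohexyl]cyclohex-3-en-1-yl}methyl formate | C[C@@H](C=C)C1=C([C@@]2(C)CCCC(C)(C)C2)CC[C@@H](COC=O)C1=O | intermediate
17 | {(1S)-2-oxo-3-[(2R)-1-oxopropan-2-yl]-4-[(1S)-1,3,3-trimethylcyclohexyl]cyclohex-3-en-1-yl}methyl formate | C[C@@H](C=O)C1=C([C@@]2(C)CCCC(C)(C)C2)CC[C@@H](COC=O)C1=O | intermediate (not isolated)
18 | (2R)-2-{(5S)-5-[(formyloxy)methyl]-6-oxo-2-[(1S)-1,3,3-trimethylcyclohexyl]cyclohex-1-en-1-yl}propanoic acid | C[C@@H](C(=O)O)C1=C([C@@]2(C)CCCC(C)(C)C2)CC[C@@H](COC=O)C1=O | target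

## Step count and risks

Total step count: 11. Longest linear sequence: 10 steps (1 → 2 → 3 → 4 → 6 → 7 → 8 → 9 → 10 → 11); step 5 is a one-step side branch.

**Step 7 (the proposed new step).** The congested alkyne may not undergo oxidative cyclisation, the seven-membered nickelacycle may suffer β-hydride elimination, or the skipped enyne may isomerise. The fallback uses known chemistry, sets out from alkyne 6 and returns at enone 12, bypassing steps 6 and 7. Markovnikov hydration of 6 (Au(I) catalyst, aqueous MeOH) gives the methyl ketone 1-[(1S)-1,3,3-trimethylcyclohexyl]ethan-1-one F1. Separately, (3R)-3-methylpent-4-enoic acid F2 (resolved from the commercial racemate) is treated with vinyllithium (2 equiv) to give (5R)-5-methylhepta-1,6-dien-3-one F3. Robinson annulation of F1, whose only enolisable position is its methyl group, with F3 (KOH, EtOH) proceeds by Michael addition to the 1,5-diketone (7R)-7-methyl-1-[(1S)-1,3,3-trimethylcyclohexyl]non-8-ene-1,5-dione F4 and then aldol condensation, the only six-membered closure available, to give 12.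

**Step 9.** The TMS dienol ether may hydrolyse in the aqueous medium before it reacts, or catalyst control at C6 may be insufficient. The fallback sets out from 12 and returns at 15. Lithium dienolate 13 (LDA, THF, −78 °C) is quenched with monomeric formaldehyde without stereocontrol, giving 15 together with its C6 epimer (6R)-2-[(2S)-but-3-en-2-yl]-6-(hydroxymethyl)-3-[(1S)-1,3,3-trimethylcyclohexyl]cyclohex-2-en-1-one F5. The two are diastereomers and are separated by preparative HPLC; F5 is re-equilibrated at C6 with catalytic DBU and recycled.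

**Step 2.** Methyl transfer to the enynone may give low ee, or 1,6- and 1,2-addition may compete. The fallback reverses the roles in the conjugate addition; it sets out from 2 and returns at 6, replacing steps 1 to 4. Hydroalumination of 2 with DIBAL-H gives the α-silyl vinylalane diisobutyl[1-(trimethylsilyl)ethenyl]alane F6. F6 adds to purchased 3-methylcyclohex-2-en-1-one under chiral NHC–Cu catalysis to give (3S)-3-methyl-3-[1-(trimethylsilyl)ethenyl]cyclohexan-1-one F7. Reetz gem-dimethylation as in step 3 gives trimethyl{1-[(1S)-1,3,3-trimethylcyclohexyl]ethenyl}silane F8. Ipso-iododesilylation with NIS (MeCN) gives (1S)-1-(1-iodoethenyl)-1,3,3-trimethylcyclohexane F9, and dehydroiodination with LDA gives 6.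

## Further compounds

F1 | step 7 | 1-[(1S)-1,3,3-trimethylcyclohexyl]ethan-1-one | CC(=O)[C@@]1(C)CCCC(C)(C)C1
F2 | step 7 | (3R)-3-methylpent-4-enoic acid | C[C@@H](C=C)CC(=O)O
F3 | step 7 | (5R)-5-methylhepta-1,6-dien-3-one | C[C@@H](C=C)CC(=O)C=C
F4 | step 7 | (7R)-7-methyl-1-[(1S)-1,3,3-trimethylcyclohexyl]non-8-ene-1,5-dione | C[C@@H](C=C)CC(=O)CCCC(=O)[C@@]1(C)CCCC(C)(C)C1
F5 | step 9 | (6R)-2-[(2S)-but-3-en-2-yl]-6-(hydroxymethyl)-3-[(1S)-1,3,3-trimethylcyclohexyl]cyclohex-2-en-1-one | C[C@@H](C=C)C1=C([C@@]2(C)CCCC(C)(C)C2)CC[C@H](CO)C1=O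
F6 | step 2 | diisobutyl[1-(trimethylsilyl)ethenyl]alane | C=C([Si](C)(C)C)[Al](CC(C)C)CC(C)C
F7 | step 2 | (3S)-3-methyl-3-[1-(trimethylsilyl)ethenyl]cyclohexan-1-one | C=C([Si](C)(C)C)[C@@]1(C)CCCC(=O)C1
F8 | step 2 | trimethyl{1-[(1S)-1,3,3-trimethylcyclohexyl]ethenyl}silane | C=C([Si](C)(C)C)[C@@]1(C)CCCC(C)(C)C1
F9 | step 2 | (1S)-1-(1-iodoethenyl)-1,3,3-trimethylcyclohexane | C=C(I)[C@@]1(C)CCCC(C)(C)C1
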